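**Retrosynthetic overview**
- Isoamoritin ⇐ its 7,3'-diacetate (final ammonolysis).
- All three aryl–prenyl C–C bonds (C6, C8, C5') are cut in one operation ⇐ a 6,8,5'-triiodide plus a tertiary allyl sulfone, joined under visible light by aryl-radical addition and sulfonyl loss (the allyl transposition delivers the linear prenyl group).
- Triiodide ⇐ hesperetin 7,3'-diacetate by one threefold iodination; the 3'-acetate hands control of ring B to the 4'-OMe group (C5').
- Diacetate ⇐ natural (2S)-hesperetin: rings A, B and C and the C2 stereocenter are bought, no ring is formed and C2 is never touched.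
- Sulfone reagent ⇐ allyl phenyl sulfone + 2 MeI.

Assumption: (2S)-hesperetin is bought as the single enantiomer (aglycone of the bulk citrus glycoside hesperidin; ee checked by chiral HPLC); where one reagent acts several times in one flask, the partly reacted compounds are numbered in the most likely order of reaction, which has no bearing on the product.

**Step 1**
Reactants: 1 (2S)-hesperetin; 2 acetic anhydride
Product: 4 (2S)-7-acetoxy-2-(3-acetoxy-4-methoxyphenyl)-5-hydroxychroman-4-one, via 7-O-acetylhesperetin 3 (not isolated)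
Conditions: Ac2O (2.2 equiv), pyridine, 0 °C to rt, 3 h
Reagents that add atoms: acetic anhydride, CC(=O)OC(C)=O
Why: Pyridine-mediated O-acetylation (nucleophilic acyl substitution) of the 7- and 3'-phenols, while the 5-OH is locked in a hydrogen bond to the C4 carbonyl and stays free, and C2 is not involved.

**Step 2**
Reactants: 4 (2S)-7-acetoxy-2-(3-acetoxy-4-methoxyphenyl)-5-hydroxychroman-4-one; 5 N-iodosuccinimide
Product: 8 (2S)-7-acetoxy-2-(3-acetoxy-5-iodo-4-methoxyphenyl)-5-hydroxy-6,8-diiodochroman-4-one, via 6-iodo diacetate 6 (not isolated), via 6,8-diiodo diacetate 7 (not isolated)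
Conditions: NIS (3.5 equiv), CF3CO2H–CH2Cl2 1:1, 0 °C to rt, dark
Reagents that add atoms: N-iodosuccinimide, O=C1CCC(=O)N1I
Why: Electrophilic aromatic iodination, in which C6 and C8 of ring A are activated by the free 5-OH and the ring oxygen, and in ring B the acetylated 3'-oxygen is only a weak director so that the 4'-OMe group sends iodine to its one free ortho position C5' (C2' and C6' are also shielded by the branched C2 carbon), with the acidic medium leaving C2 unchanged.

**Step 3**
Reactants: 9 allyl phenyl sulfone; 10 iodomethane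
Product: 14 [(2-methylbut-3-en-2-yl)sulfonyl]benzene, via lithiated allyl phenyl sulfone 11 (not isolated), via but-3-en-2-yl phenyl sulfone 12 (not isolated), via lithiated but-3-en-2-yl phenyl sulfone 13 (not isolated)
Conditions: n-BuLi (1.05 equiv), THF, −78 °C, then MeI (1.1 equiv); n-BuLi (1.05 equiv), −78 °C, then MeI (1.2 equiv), −78 to 0 °C
Reagents that add atoms: iodomethane, CI
Why: Twofold α-alkylation of a sulfonyl-stabilised allyl carbanion, which is methylated at the carbon next to sulfur each time and so gives the tertiary allyl sulfone (the stereocenter of racemic 12 disappears in 14).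

**Step 4**
Reactants: 8 (2S)-7-acetoxy-2-(3-acetoxy-5-iodo-4-methoxyphenyl)-5-hydroxy-6,8-diiodochroman-4-one; 14 [(2-methylbut-3-en-2-yl)sulfonyl]benzene
Product: 17 (2S)-7-acetoxy-2-[3-acetoxy-4-methoxy-5-(3-methylbut-2-enyl)phenyl]-5-hydroxy-6,8-bis(3-methylbut-2-enyl)chroman-4-one, via 6-prenyl-8,5'-diiodo diacetate 15 (not isolated), via 6,8-diprenyl-5'-iodo diacetate 16 (not isolated)
Conditions: 4CzIPN (5 mol %), Et3N (9 equiv), 14 (12 equiv), dry degassed MeCN (0.03 M), 450 nm LEDs, 20 °C, 16 h; aqueous work-up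
Reagents that add atoms: [(2-methylbut-3-en-2-yl)sulfonyl]benzene, C=CC(C)(C)S(=O)(=O)c1ccccc1
Why: Proposed new method: threefold radical ipso-prenylation of an aryl triiodide with allyl transposition, in which photoexcited 4CzIPN oxidises Et3N to an α-aminoalkyl radical that abstracts iodine from each C–I bond (halogen-atom transfer, indifferent to the two ortho substituents of ring A and to the electron-rich ring B), the aryl σ-radical adds to the unhindered CH2= end of 14 and the adduct radical expels PhSO2• (reduced to sulfinate by the reduced photocatalyst), so every new bond is made to CH2 and the alkene ends up as the 3-methylbut-2-enyl group, while the 450 nm light is not absorbed by the flavanone and no strong base is present, so C2 stays S; the closest known reaction type is the photoredox halogen-atom-transfer allylation of alkyl iodides with allyl sulfones (radical SH2' allyl transfer of the Keck allylation kind).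

**Step 5**
Reactants: 17 (2S)-7-acetoxy-2-[3-acetoxy-4-methoxy-5-(3-methylbut-2-enyl)phenyl]-5-hydroxy-6,8-bis(3-methylbut-2-enyl)chroman-4-one
Product: 19 isoamoritin, via 3'-O-acetylisoamoritin 18 (not isolated)
Conditions: NH3 (7 M in MeOH, 20 equiv), degassed, 0 °C, 1 h; AcOH quench
Reagents that add atoms: none
Why: Ammonolysis of the two aryl acetates (acyl transfer to NH3) under conditions too mild for the prenyl groups or the ketone, and the 7-OH freed first is ionised by ammonia, which disfavours retro-oxa-Michael opening of ring C and keeps C2 as S.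

**Compound list**
1 | (2S)-hesperetin, (2S)-5,7-dihydroxy-2-(3-hydroxy-4-methoxyphenyl)chroman-4-one | COc1c(O)cc([C@@H]2CC(=O)c3c(O)cc(O)cc3O2)cc1 | starting material
2 | acetic anhydride | CC(=O)OC(C)=O | starting material
3 | 7-O-acetylhesperetin, (2S)-7-acetoxy-5-hydroxy-2-(3-hydroxy-4-methoxyphenyl)chroman-4-one | COc1c(O)cc([C@@H]2CC(=O)c3c(O)cc(OC(C)=O)cc3O2)cc1 | intermediate (not isolated)
4 | (2S)-7-acetoxy-2-(3-acetoxy-4-methoxyphenyl)-5-hydroxychroman-4-one | COc1c(OC(C)=O)cc([C@@H]2CC(=O)c3c(O)cc(OC(C)=O)cc3O2)cc1 | intermediate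
5 | N-iodosuccinimide | O=C1CCC(=O)N1I | starting material
6 | (2S)-7-acetoxy-2-(3-acetoxy-4-methoxyphenyl)-5-hydroxy-6-iodochroman-4-one | COc1c(OC(C)=O)cc([C@@H]2CC(=O)c3c(O)c(I)c(OC(C)=O)cc3O2)cc1 | intermediate (not isolated)
7 | (2S)-7-acetoxy-2-(3-acetoxy-4-methoxyphenyl)-5-hydroxy-6,8-diiodochroman-4-one | COc1c(OC(C)=O)cc([C@@H]2CC(=O)c3c(O)c(I)c(OC(C)=O)c(I)c3O2)cc1 | intermediate (not isolated)
8 | (2S)-7-acetoxy-2-(3-acetoxy-5-iodo-4-methoxyphenyl)-5-hydroxy-6,8-diiodochroman-4-one | COc1c(OC(C)=O)cc([C@@H]2CC(=O)c3c(O)c(I)c(OC(C)=O)c(I)c3O2)cc1I | intermediate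
9 | allyl phenyl sulfone | C=CCS(=O)(=O)c1ccccc1 | starting material
10 | iodomethane | CI | starting material
11 | [1-(phenylsulfonyl)allyl]lithium | [Li]C(C=C)S(=O)(=O)c1ccccc1 | intermediate (not isolated)
12 | (but-3-en-2-ylsulfonyl)benzene, racemic | C=CC(C)S(=O)(=O)c1ccccc1 | intermediate (not isolated)
13 | [2-(phenylsulfonyl)but-3-en-2-yl]lithium | [Li]C(C)(C=C)S(=O)(=O)c1ccccc1 | intermediate (not isolated)
14 | [(2-methylbut-3-en-2-yl)sulfonyl]benzene | C=CC(C)(C)S(=O)(=O)c1ccccc1 | intermediate
15 | (2S)-7-acetoxy-2-(3-acetoxy-5-iodo-4-methoxyphenyl)-5-hydroxy-8-iodo-6-(3-methylbut-2-enyl)chroman-4-one | COc1c(OC(C)=O)cc([C@@H]2CC(=O)c3c(O)c(CC=C(C)C)c(OC(C)=O)c(I)c3O2)cc1I | intermediate (not isolated)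
16 | (2S)-7-acetoxy-2-(3-acetoxy-5-iodo-4-methoxyphenyl)-5-hydroxy-6,8-bis(3-methylbut-2-enyl)chroman-4-one | COc1c(OC(C)=O)cc([C@@H]2CC(=O)c3c(O)c(CC=C(C)C)c(OC(C)=O)c(CC=C(C)C)c3O2)cc1I | intermediate (not isolated)
17 | (2S)-7-acetoxy-2-[3-acetoxy-4-methoxy-5-(3-methylbut-2-enyl)phenyl]-5-hydroxy-6,8-bis(3-methylbut-2-enyl)chroman-4-one | COc1c(OC(C)=O)cc([C@@H]2CC(=O)c3c(O)c(CC=C(C)C)c(OC(C)=O)c(CC=C(C)C)c3O2)cc1CC=C(C)C | intermediate
18 | 3'-O-acetylisoamoritin, (2S)-2-[3-acetoxy-4-methoxy-5-(3-methylbut-2-enyl)phenyl]-5,7-dihydroxy-6,8-bis(3-methylbut-2-enyl)chroman-4-one | COc1c(OC(C)=O)cc([C@@H]2CC(=O)c3c(O)c(CC=C(C)C)c(O)c(CC=C(C)C)c3O2)cc1CC=C(C)C | intermediate (not isolated)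
19 | isoamoritin, (2S)-5,7-dihydroxy-2-[3-hydroxy-4-methoxy-5-(3-methylbut-2-enyl)phenyl]-6,8-bis(3-methylbut-2-enyl)chroman-4-one | COc1c(O)cc([C@@H]2CC(=O)c3c(O)c(CC=C(C)C)c(O)c(CC=C(C)C)c3O2)cc1CC=C(C)C | target

**Step count**
Total: 5 steps (four on the main line, one to make reagent 14). Longest linear sequence: 4 steps (1, 2, 4, 5 from (2S)-hesperetin).

**Steps most likely to fail**

Step 4 (the proposed new step). The risks are sulfonyl-radical-induced 1,3-isomerisation of 14 to unreactive prenyl phenyl sulfone (hence the large excess), hydrodeiodination of the aryl radicals, and incomplete threefold conversion. The fallback is known chemistry; it sets out from 8 and comes back at 17. It is a threefold Stille coupling of 8 with commercial tributyl(3-methylbut-2-enyl)stannane (4.5 equiv), Pd(PPh3)4 (10 mol %, zerovalent palladium), DMF, 90 °C, dark. The prenyl group is transferred through its CH2 end, as is usual for prenylstannanes, so 17 is formed directly (new compounds: none F0).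

Step 2 (site of iodination in ring B). Iodination para to the 3'-acetoxy group (C6') could compete with the wanted C5' attack. The fallback sets out from 4 and comes back at 8; it replaces electronic control by steric control.
- First, C–H borylation with [Ir(OMe)(cod)]2 (3 mol %), 4,4'-di-tert-butyl-2,2'-bipyridine and B2pin2 (2.5 equiv) in THF at 70 °C. C6, C8 and C2' each lie between two substituents and C6' lies next to the branched C2 carbon, so the C–H beside the flat methoxy group reacts. This gives (2S)-7-acetoxy-2-[3-acetoxy-4-methoxy-5-(4,4,5,5-tetramethyl-1,3,2-dioxaborolan-2-yl)phenyl]-5-hydroxychroman-4-one F1.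
- Then NIS (3.3 equiv) in MeCN at 60 °C iodinates C6 and C8 and replaces boron by iodine (ipso-iododeboronation), giving 8.

Step 5 (C2 integrity under basic deacetylation). Ammonia could cause partial retro-oxa-Michael opening and loss of ee. The fallback sets out from 8 and comes back at 19; it removes the acetates under acid before any prenyl group is present.
- HCl (1.25 M in MeOH), 0 °C to rt, gives (2S)-5,7-dihydroxy-2-(3-hydroxy-5-iodo-4-methoxyphenyl)-6,8-diiodochroman-4-one F2 by acid-catalysed transesterification, which cannot racemise C2 by the base pathway.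
- F2 is then prenylated with 14 under the conditions of step 4 (or by the Stille coupling above) to give 19 directly.

**Further compounds**
F0 | step 4 | none | none
F1 | step 2 | (2S)-7-acetoxy-2-[3-acetoxy-4-methoxy-5-(4,4,5,5-tetramethyl-1,3,2-dioxaborolan-2-yl)phenyl]-5-hydroxychroman-4-one | COc1c(OC(C)=O)cc([C@@H]2CC(=O)c3c(O)cc(OC(C)=O)cc3O2)cc1B1OC(C)(C)C(C)(C)O1
F2 | step 5 | (2S)-5,7-dihydroxy-2-(3-hydroxy-5-iodo-4-methoxyphenyl)-6,8-diiodochroman-4-one | COc1c(O)cc([C@@H]2CC(=O)c3c(O)c(I)c(O)c(I)c3O2)cc1I
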